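## Structural features

The target is one six-membered carbocycle, a cyclohexa-1,4-diene (C1=C2 and C4=C5), numbered here C1 (carries the chain), C2 (vinyl CH), C3 (CH–OH), C4 (vinyl CH), C5 (C–OMe) and C6 (CH–OAc). A (R)-2-acetoxytridecyl chain is attached to C1 through its CH2 group, so the chain stereocentre C2' is one methylene away from the ring. The ring stereocentres C3 (S) and C6 (S) are not adjacent to each other or to C2'. They face each other across the ring (1,4) and their oxygens are trans. Both ring carbinol carbons are doubly allylic, and C3–OH with C4=C5–OMe is a vinylogous hemiacetal. Loss of water or acetic acid gives an arene and hydrolysis of the enol ether gives an enone, so acid, base, prolonged heating in solution and oxidants all endanger the ring. In oxidation level the ring is a 2-methoxy-6-alkyl-1,4-benzoquinone that has taken up one hydride at each carbonyl carbon. The difficulty is to deliver these two hydrogens to opposite faces with absolute control, to distinguish the two oxygens (O6 acetylated, O3 free), and never to let a ketone or a leaving group at C3 or C6 coexist with both ring double bonds. The plan uses the C1=C2 bond of quinone 10, the only dienophilic bond because C4=C5 carries the donor methoxy group. Bridging it with cyclopentadiene makes C1 quaternary, which blocks tautomerisation to a hydroquinone, and folds the ring so that the C3 and C6 carbonyls each have one open (convex) and one closed (concave) face.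

## Logic of the disconnections

**17 back to 16.** C1 and C2 of 17 are reconnected, on one face, to the two termini of 11. In the forward direction the two C–C σ bonds between C1/C2 and the bridgeheads are cut. Cutting here means that no reagent ever meets the free cyclohexadiene: the last operation is a reagent-free cycloreversion. Five carbons are added on paper, but the fragile monocycle becomes a robust tricycle. The forward step must let the fragmentation outrun thermal loss of acetic acid. This calls for short-contact gas-phase pyrolysis and for freeing O3 beforehand, because a C3 ester could shift or eliminate and a later deprotection would expose 17 to reagents.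

**16 back to 13 (through 15 and 14).** The O3–acyl bond of a temporary chloroacetate, the O6–acetyl bond and the C3–O bond are disconnected, the last with inversion. The trans diol pattern cannot come from hydride delivery alone, because both hydrides must enter from the same open face. One carbinol is therefore inverted, and C3 is the only one that can be (C6 is neopentylic). The inverting ester also serves as the label that keeps O3 distinct while O6 is acetylated. The forward steps require displacement at C3 only, from the convex face, and an ester that can be removed beside two acetates.

**13 back to 12.** The C3–H and C6–H bonds are cut. Both carbonyls return, the vinylogous ester at C3 and the more electrophilic ketone at C6. The gain is an enedione whose faces are differentiated by the bridge. The forward step must be a 1,2-reduction of both carbonyls from the convex face that spares the chain acetate.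

**12 back to 10 and 11.** The C1–C(bridgehead) and C2–C(bridgehead) bonds are cut. This removes one ring and four stereocentres in one operation and leads to a flat, achiral ring and a commodity diene. The forward step must select the C1=C2 bond, the endo mode and one face of the alkene. The first two are inherent to the substrate and the third must come from a chiral Lewis acid.

**10 back to 9 and 8.** The C=O oxygen para to the phenolic oxygen is removed, then the O–benzyl bond is reformed. In 9 both ortho positions are substituted and the para position is free, so oxidation can only give the para-quinone. The chain acetate is already present, so the quinone is never exposed to acylation conditions or to a free chain hydroxyl. The phenol must be unmasked under neutral conditions, hence benzyl and hydrogenolysis.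

**8 back to 5 and 3 (through 6 and 7).** The aryl–C1' bond and the O2'–acetyl bond are cut. This separates the arene from the chain at the only C–C bond that joins them and traces the C2' stereocentre to an epoxide. The forward step must attack the terminal epoxide carbon only, so that C2' is untouched, and the alkoxide is acetylated in the same flask.

**5 back to 4, and 3 back to 2 and 1.** The O–benzyl bond is cut to reach a commercial bromophenol. The epoxide is traced to the racemate and then to the terminal alkene by removing the epoxide oxygen. The only demand is a resolution that leaves the (R)-epoxide in high enantiomeric purity.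

## Other disconnections considered

**Alternative 1:** The cut is the C4=C5 enol-ether double bond. The open-chain precursor would be methyl ester A1. In A1, C5 is the ester carbonyl, C6 carries a triethylsilyl ether, C1=C2 is a (Z)-trisubstituted alkene, and C3 carries a tert-butyldimethylsilyl ether and a vinyl group. The key step would treat A1 with the titanium ethylidene reagent made from TiCl4, Zn, catalytic PbCl2, TMEDA and CH3CHBr2. The reagent should exchange with the vinyl group and then olefinate the ester carbonyl within the same molecule to give the tris-silyl ring diene A2.

- In favour: the methoxy enol ether comes directly from a methyl ester. No arene or quinone is involved, so no oxidation level has to be adjusted. The three stereocentres would be set one at a time by acyclic reactions of well-understood sense. The ring would close near room temperature and not in a pyrolysis tube. On these four points the alternative equals or betters the chosen plan.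
- Against: A1 needs a geometrically pure trisubstituted alkene flanked by two carbinol centres, which is a long synthesis in itself. Olefinic-ester cyclisation is best supported for rings that contain the ester oxygen, and closing a carbocycle to a 1-methoxycyclohexadiene is a less certain extension. The reagent is used in large excess and is Lewis acidic, and A2 is as prone to ionisation and aromatisation as the target. After ring closure, three silyl ethers must still be exchanged for two acetates and one free hydroxyl on the unprotected diene.
- Comparison: on structure, the alternative builds the fragile ring early in its final form and then manipulates it, whereas the chosen plan keeps it locked until the last step. On mechanism, a metathesis–olefination cascade on a polyfunctional ester stands against a catalysed cycloaddition and a cycloreversion, both of simple and predictable course. On step economy, the alternative would probably need well over fifteen steps against twelve.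

**Alternative 2:** The cut is the C1–C6 σ bond. The precursor would be A3, a (Z)-alkenyl iodide at C1 tethered through C2, C3 (silyl ether) and the C4=C5 enol ether to an aldehyde at C6. Under CrCl2 with catalytic NiCl2 and a chiral sulfonamide ligand, the alkenylchromium species should add to the aldehyde, closing the ring and creating the C6 carbinol of A4.

- In favour: ring and C6 stereocentre arise together under mild, nearly neutral conditions. O6 emerges free and already distinguished from O3, so there is no inversion and no temporary ester. The chain acetate is in place. On differentiation of the oxygens this alternative is better than the chosen plan.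
- Against: A3 is a 2-methoxy-enal with two stereodefined double bonds and is itself difficult to make and to keep geometrically pure. In a six-membered ring closure the sense at C6 is set by the ring-forming transition state as much as by the ligand, and C3 is too remote to help, so the trans relationship is not assured. The product is a doubly allylic alkoxide bound to Lewis-acidic trivalent chromium, which invites ionisation and aromatisation. Chromium is needed in stoichiometric amount. Acetylation and desilylation of the free diene follow.
- Comparison: on structure, the alternative again handles the unprotected diene for its last steps. On mechanism, its stereocontrol at C6 rests on a ligand effect in an intramolecular setting, against facial shielding by a rigid bridge in the chosen plan. The two plans are equal in needing one catalyst-controlled step. On step economy, the alternative would be longer because of A3.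

**Alternative 3:** The cut is the C1=C2 double bond. The acyclic triene A5 carries a 1,1-disubstituted alkene at C1, the acetate at C6, the (E)-enol ether C4=C5 and a vinyl group on the silylated carbinol C3. Ring-closing metathesis with the second-generation Grubbs catalyst, (H2IMes)(PCy3)Cl2Ru=CHPh, should give A6, the 3-O-triethylsilyl ether of the target.

- In favour: closure of a six-membered ring with a trisubstituted alkene is among the most dependable metathesis reactions. The catalyst is neutral and tolerates esters. Both acetates are in place and only one desilylation remains. No thermal step is needed. In late-stage economy and mildness of ring formation the alternative equals or betters the chosen plan.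
- Against: the difficulty moves to A5, a stereodefined trisubstituted enol ether between two carbinol centres, each of which must be set separately. The enol ether can capture ruthenium as an unreactive alkoxycarbene. Ruthenium hydrides formed on catalyst decay can isomerise the 1,4-diene, after which acetic acid is lost easily. The final desilylation is carried out on the doubly allylic system.
- Comparison: on structure, the alternative needs three independently controlled stereocentres and one alkene geometry, against one catalyst-controlled step plus substrate control. On mechanism, both ring-forming steps are well understood, and this is a point of equality. On step economy, the alternative has the shorter end game but would probably be longer overall.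

Key step: step 7

Assumption: the sense of step 2 is assigned from the accepted model that the (R,R)-cobalt salen complex leaves the (R)-epoxide; if this sense proved opposite, the mirror-image catalyst would be used and nothing else would change. In step 7 the oxazaborolidinium ion from α,α-diphenylprolinol is used as the enantiomer that exposes the C1-Si/C2-Re face of 10.

Remark on the structures: re-derivation of the configurations gives the target as 3S,6S,2'R with O3 and O6 trans, and shows that 12 (endo, bridge on the C1-Si/C2-Re face, C1 S, C2 R) is the isomer that leads to it. Compounds 10 and 12 are therefore kept unchanged. The corrections concern the sequence around them: the chain acetate is installed before the quinone exists, the phenol is 2,6-disubstituted so that only the para-quinone can form, and the temporary ester is removed before the cycloreversion.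

## Route

Step 1
Reactants: 1 1-tridecene
Product: 2 rac-2-undecyloxirane (racemic 1,2-epoxytridecane)
Conditions: mCPBA, CH2Cl2, 0 °C to rt
Reagents that add atoms: 3-chloroperoxybenzoic acid, OOC(=O)c1cccc(Cl)c1
Why: Prilezhaev epoxidation of an unactivated terminal alkene is a concerted oxygen transfer with no selectivity issue; the racemate is the substrate needed for the resolution.

Step 2
Reactants: 2 rac-2-undecyloxirane
Product: 3 (R)-2-undecyloxirane
Conditions: (R,R)-(salen)Co(OAc) [salen = N,N'-bis(3,5-di-tert-butylsalicylidene)-1,2-cyclohexanediaminate] (0.5 mol%), H2O (0.55 equiv), THF (minimum), 0 °C to rt; distillation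
Reagents that add atoms: none
Why: Hydrolytic kinetic resolution, in which the chiral trivalent cobalt complex delivers water to the (S)-epoxide much faster than to its mirror image, so that the (R)-epoxide should remain in high enantiomeric purity and is distilled from the diol; this sets C2' of the target.

Step 3
Reactants: 4 2-bromo-6-methoxyphenol
Product: 5 2-(benzyloxy)-1-bromo-3-methoxybenzene
Conditions: BnBr, K2CO3, DMF, rt
Reagents that add atoms: benzyl bromide, BrCc1ccccc1
Why: Williamson etherification of the phenoxide; benzyl is chosen because it survives the Grignard reagent and is later removed by neutral hydrogenolysis that leaves a secondary acetate untouched.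

Step 4
Reactants: 5 2-(benzyloxy)-1-bromo-3-methoxybenzene; 3 (R)-2-undecyloxirane
Product: 8 (R)-1-[2-(benzyloxy)-3-methoxyphenyl]tridecan-2-yl acetate, via aryl Grignard reagent 6 (not isolated), via bromomagnesium alkoxide 7 (not isolated)
Conditions: Mg, THF, 45 °C; CuI (10 mol%), 3, −30 to 0 °C; Ac2O, DMAP (cat.), 0 °C to rt
Reagents that add atoms: acetic anhydride, CC(=O)OC(C)=O
Why: Copper-catalysed SN2 opening of a terminal epoxide by an aryl Grignard reagent occurs at the unsubstituted carbon, so the aryl–CH2 bond forms without touching the stereocentre (R retained); the magnesium alkoxide is acetylated in the same flask, which puts the final chain acetate in place before any quinone exists.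

Step 5
Reactants: 8 (R)-1-[2-(benzyloxy)-3-methoxyphenyl]tridecan-2-yl acetate
Product: 9 (R)-1-(2-hydroxy-3-methoxyphenyl)tridecan-2-yl acetate
Conditions: H2 (1 atm), Pd/C (10% Pd), EtOAc, rt
Reagents that add atoms: none
Why: Catalytic hydrogenolysis cleaves the aryl benzyl ether under neutral conditions; the homobenzylic acetate and the arene are not affected.

Step 6
Reactants: 9 (R)-1-(2-hydroxy-3-methoxyphenyl)tridecan-2-yl acetate
Product: 10 2-methoxy-6-[(R)-2-acetoxytridecyl]-1,4-benzoquinone
Conditions: ON(SO3K)2 (2.5 equiv), KH2PO4 buffer (pH ca. 6), acetone–H2O, rt
Reagents that add atoms: potassium nitrosodisulfonate, [K+].[K+].[O]N(S(=O)(=O)[O-])S(=O)(=O)[O-]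
Why: Teuber oxidation, in which one nitrosodisulfonate radical abstracts the phenolic hydrogen and a second couples at the para carbon before imidodisulfonate is lost; both ortho positions are substituted and the para position is free, so only the para-quinone can form, and the near-neutral buffer spares the acetate.

Step 7
Reactants: 10 2-methoxy-6-[(R)-2-acetoxytridecyl]-1,4-benzoquinone; 11 cyclopentadiene
Product: 12 endo cyclopentadiene adduct of 10 (cis-fused tricyclic enedione; bridge across C1–C2 on the C1-Si/C2-Re face; C1 S, C2 R; enedione ring syn to the norbornene C=C)
Conditions: oxazaborolidine from α,α-diphenylprolinol and tri-o-tolylboroxine (20 mol%, whichever catalyst enantiomer leads to 12), Tf2NH (20 mol%), CH2Cl2, −78 °C; 11 (5 equiv, freshly distilled from the commercial dimer); light excluded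
Reagents that add atoms: none
Why: The N-protonated oxazaborolidine is a chiral boron Lewis acid that binds the more basic C3 carbonyl oxygen (the vinylogous ester) through the lone pair syn to C2–H, lowering the LUMO of the C1=C2 bond, and cyclopentadiene then adds in a concerted suprafacial [4+2] cycloaddition. The closest known reaction type is the oxazaborolidinium-catalysed enantioselective Diels–Alder reaction of unsymmetrical benzoquinones. One ring is closed, the six-membered carbocycle of the norbornene, by intermolecular cycloaddition in which both new C–C bonds (at C1 and C2) form in one step on the same face, giving the cis-fused tricycle. The configurations at C1 and C2 are controlled by the catalyst, whose aryl group covers one face of the bound alkene so that the diene enters the C1-Si/C2-Re face; the two bridgehead centres follow from the endo rule (secondary overlap of the diene with the C3 and C6 carbonyls) and the suprafacial addition. Site selectivity for C1=C2 over C4=C5 is secured by the methoxy group, which makes C4=C5 an electron-rich, poorly dienophilic bond. The remote (R) centre of the chain should not influence the face, but it turns any minor face isomer into a diastereomer that can be removed by chromatography. The low temperature keeps the uncatalysed background reaction slow, and exclusion of light avoids the intramolecular [2+2] photocyclisation typical of such adducts.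

Step 8
Reactants: 12 endo cyclopentadiene adduct of 10
Product: 13 bridged endo,endo-diol (12 with C3=O and C6=O reduced; both OH on the concave face, syn to the norbornene C=C; C3 R, C6 S)
Conditions: NaBH4 (3 equiv), CeCl3·7H2O (2.2 equiv), MeOH–CH2Cl2, −40 to 0 °C; NaHCO3 work-up
Reagents that add atoms: none
Why: Luche reduction gives cerium-assisted 1,2-hydride addition to both conjugated carbonyls and tolerates the acetate; the concave face is closed by the norbornene bridge, so hydride enters C3 and C6 from the convex face and both hydroxyls end up endo. The work-up is kept neutral because the C3 carbinol is a vinylogous hemiacetal.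

Step 9
Reactants: 13 bridged endo,endo-diol
Product: 14 bridged 3-exo-chloroacetate 6-endo-alcohol (C3 inverted to S; C6 S)
Conditions: ClCH2CO2H, PPh3, DIAD (1.5 equiv each), toluene–THF, −20 to 0 °C
Reagents that add atoms: chloroacetic acid, OC(=O)CCl
Why: Mitsunobu reaction; only C3 can be displaced because C6 is neopentylic (next to quaternary C1), and the carboxylate attacks the C3 oxyphosphonium from the open convex face with inversion. Any leakage through the methoxy-stabilised allyl cation would be intercepted from the same convex face; chloroacetic acid is the standard pronucleophile for hindered carbinols and its ester is removable beside acetates.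

Step 10
Reactants: 14 bridged 3-exo-chloroacetate 6-endo-alcohol
Product: 15 bridged 3-exo-chloroacetate 6-endo-acetate
Conditions: Ac2O, pyridine, DMAP (cat.), CH2Cl2, 0 °C to rt
Reagents that add atoms: acetic anhydride, CC(=O)OC(C)=O
Why: Nucleophile-catalysed acylation of the only free hydroxyl, with no bond to a stereocentre broken; endo hydroxyls of such adducts acetylate normally and the chloroacetate tolerates these conditions at or below room temperature.

Step 11
Reactants: 15 bridged 3-exo-chloroacetate 6-endo-acetate
Product: 16 bridged 3-exo-alcohol 6-endo-acetate
Conditions: thiourea, NaHCO3, EtOH–THF, 50 °C
Reagents that add atoms: none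
Why: Thiourea S-alkylates the chloroacetyl group and the isothiouronium salt cyclises onto the ester carbonyl, releasing the C3 alcohol with retention while both acetates survive; it is done on the bridged compound, which cannot aromatise, so the target itself never meets this reagent.

Step 12
Reactants: 16 bridged 3-exo-alcohol 6-endo-acetate
Product: 17 target, (1S,4S)-6-[(2R)-2-acetoxytridecyl]-4-hydroxy-2-methoxycyclohexa-2,5-dien-1-yl acetate (ring numbering of this text: C3 S, C6 S)
Conditions: flash vacuum pyrolysis, 450–480 °C, ca. 0.001 mbar, base-washed quartz tube, inlet 150–180 °C, trap −196 °C
Reagents that add atoms: none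
Why: Thermal retro-Diels–Alder cycloreversion expels cyclopentadiene and restores the C1=C2 bond without touching C3, C6 or C2'. A unimolecular fragmentation with a high pre-exponential factor is favoured by high temperature and millisecond contact time over the more ordered side reactions (acetate shifts, ester pyrolysis, loss of acetic acid), and no reagent is present.

## Compound list

1 | 1-tridecene | C=CCCCCCCCCCCC | starting material
2 | rac-2-undecyloxirane | CCCCCCCCCCCC1CO1 | intermediate
3 | (R)-2-undecyloxirane | CCCCCCCCCCC[C@@H]1CO1 | intermediate
4 | 2-bromo-6-methoxyphenol | COc1cccc(Br)c1O | starting material
5 | 2-(benzyloxy)-1-bromo-3-methoxybenzene | COc1cccc(Br)c1OCc1ccccc1 | intermediate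
6 | [2-(benzyloxy)-3-methoxyphenyl]magnesium bromide | COc1cccc([Mg]Br)c1OCc1ccccc1 | intermediate (not isolated)
7 | bromomagnesium (R)-1-[2-(benzyloxy)-3-methoxyphenyl]tridecan-2-olate | CCCCCCCCCCC[C@H](Cc1cccc(OC)c1OCc1ccccc1)O[Mg]Br | intermediate (not isolated)
8 | (R)-1-[2-(benzyloxy)-3-methoxyphenyl]tridecan-2-yl acetate | CCCCCCCCCCC[C@H](Cc1cccc(OC)c1OCc1ccccc1)OC(C)=O | intermediate
9 | (R)-1-(2-hydroxy-3-methoxyphenyl)tridecan-2-yl acetate | CCCCCCCCCCC[C@H](Cc1cccc(OC)c1O)OC(C)=O | intermediate
10 | 2-methoxy-6-[(R)-2-acetoxytridecyl]-1,4-benzoquinone | CCCCCCCCCCC[C@H](CC1=CC(=O)C=C(OC)C1=O)OC(C)=O | intermediate
11 | cyclopentadiene (distilled from the commercial dimer before use) | C1=CC=CC1 | starting material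
12 | endo cyclopentadiene adduct of 10 (C1 S, C2 R) | CCCCCCCCCCC[C@H](C[C@@]12C(=O)C(OC)=CC(=O)[C@@H]1[C@@H]1C=C[C@H]2C1)OC(C)=O | intermediate
13 | bridged endo,endo-diol (C3 R, C6 S) | CCCCCCCCCCC[C@H](C[C@@]12[C@H](O)C(OC)=C[C@H](O)[C@@H]1[C@@H]1C=C[C@H]2C1)OC(C)=O | intermediate
14 | bridged 3-exo-chloroacetate 6-endo-alcohol (C3 S, C6 S) | CCCCCCCCCCC[C@H](C[C@@]12[C@H](O)C(OC)=C[C@@H](OC(=O)CCl)[C@@H]1[C@@H]1C=C[C@H]2C1)OC(C)=O | intermediate
15 | bridged 3-exo-chloroacetate 6-endo-acetate | CCCCCCCCCCC[C@H](C[C@@]12[C@H](OC(C)=O)C(OC)=C[C@@H](OC(=O)CCl)[C@@H]1[C@@H]1C=C[C@H]2C1)OC(C)=O | intermediate
16 | bridged 3-exo-alcohol 6-endo-acetate | CCCCCCCCCCC[C@H](C[C@@]12[C@H](OC(C)=O)C(OC)=C[C@@H](O)[C@@H]1[C@@H]1C=C[C@H]2C1)OC(C)=O | intermediate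
17 | (1S,4S)-6-[(2R)-2-acetoxytridecyl]-4-hydroxy-2-methoxycyclohexa-2,5-dien-1-yl acetate | CCCCCCCCCCC[C@H](CC1=C[C@H](O)C=C(OC)[C@H]1OC(C)=O)OC(C)=O | target

## Step count and least certain steps

Total step count: 12. Longest linear sequence: 11 steps (1, 2, 4, 5, 6, 7, 8, 9, 10, 11, 12, counted from 1); the branch from 4 contributes step 3.

**Step 7 (key step).** The most likely failure is poor facial selectivity or a sluggish catalysed reaction. The reacting alkene is trisubstituted, and the chain with its Lewis-basic acetate sits next to the catalyst-binding site, so the uncatalysed pathway may compete. The fallback sets out from 10 and returns at 12. Compounds 10 and 11 are combined without a catalyst (CH2Cl2, 0 °C to rt). Site and endo selectivity are inherent to the substrate, so two endo adducts are expected: 12 and the face-isomeric endo adduct F1. They are diastereomers because of the chain stereocentre and are separated by preparative chromatography (if necessary after step 8, as the more polar diols). Half of the material is lost, but no selectivity has to come from a catalyst.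

**Step 12.** What may go wrong is thermal loss of acetic acid or water from the doubly allylic diene with aromatisation, a 1,3-shift of the C6 acetate, pyrolysis of the chain acetate, or incomplete volatilisation of the hydroxyl-bearing substrate with decomposition on the hot surface. The fallback sets out from 15 and returns at 17. Compound 15, which has no free hydroxyl and should be more volatile, is pyrolysed under the same conditions to the 3-O-chloroacetate of the target F2. The chloroacetyl group is then removed at room temperature with hydrazinedithiocarbonate, or with thiourea and NaHCO3, to give 17.

**Step 9.** The risks are: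
- activation at the wrong hydroxyl or formation of a cyclic phosphorane spanning both;
- ionisation of the C3 oxyphosphonium to the methoxy-stabilised cation, followed by capture at C5 (and collapse to an enone on work-up, as in a Stork–Danheiser transposition) or transannular capture by O6;
- elimination towards C2.

The fallback sets out from 12 and returns at 15, and differentiates the oxygens at the carbonyl stage:
- NaBH4 (one hydride equivalent) with CeCl3·7H2O at −78 °C should reduce only the more electrophilic C6 ketone, the C3 carbonyl being a deactivated vinylogous ester, to give the 6-endo-hydroxy enone F3.
- Acetylation (Ac2O, pyridine, DMAP) gives the 6-endo-acetoxy enone F4.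
- Luche reduction at 0 °C gives the 3-endo-alcohol 6-endo-acetate F5.
- The Mitsunobu reaction with chloroacetic acid is then run on a substrate with a single hydroxyl and no free O6, giving 15.

This is one step longer.

**Step 10.** The risk is slow acylation of the concave, neopentylic hydroxyl. Forcing conditions could let the amine catalysts displace chloride from the chloroacetate. The fallback sets out from 13 and returns at 16, and uses an ester that is inert to acylation catalysts:
- Mitsunobu reaction of 13 with levulinic acid gives the 3-exo-levulinate 6-endo-alcohol F6.
- Acetylation under forcing conditions (Ac2O, Et3N, DMAP, 40 °C) gives the 3-exo-levulinate 6-endo-acetate F7.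
- Hydrazine acetate in pyridine-buffered solution at rt removes the levulinate and gives 16.

## Further compounds

F1 | step 7 | face-isomeric endo cyclopentadiene adduct of 10 (bridge on the C1-Re/C2-Si face) | CCCCCCCCCCC[C@H](C[C@]12C(=O)C(OC)=CC(=O)[C@H]1[C@H]1C=C[C@@H]2C1)OC(C)=O
F2 | step 12 | 3-O-chloroacetate of the target | CCCCCCCCCCC[C@H](CC1=C[C@H](OC(=O)CCl)C=C(OC)[C@H]1OC(C)=O)OC(C)=O
F3 | step 9 | bridged 6-endo-hydroxy enone (C3 ketone retained) | CCCCCCCCCCC[C@H](C[C@@]12[C@H](O)C(OC)=CC(=O)[C@@H]1[C@@H]1C=C[C@H]2C1)OC(C)=O
F4 | step 9 | bridged 6-endo-acetoxy enone | CCCCCCCCCCC[C@H](C[C@@]12[C@H](OC(C)=O)C(OC)=CC(=O)[C@@H]1[C@@H]1C=C[C@H]2C1)OC(C)=O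
F5 | step 9 | bridged 3-endo-alcohol 6-endo-acetate | CCCCCCCCCCC[C@H](C[C@@]12[C@H](OC(C)=O)C(OC)=C[C@H](O)[C@@H]1[C@@H]1C=C[C@H]2C1)OC(C)=O
F6 | step 10 | bridged 3-exo-levulinate 6-endo-alcohol | CCCCCCCCCCC[C@H](C[C@@]12[C@H](O)C(OC)=C[C@@H](OC(=O)CCC(C)=O)[C@@H]1[C@@H]1C=C[C@H]2C1)OC(C)=O
F7 | step 10 | bridged 3-exo-levulinate 6-endo-acetate | CCCCCCCCCCC[C@H](C[C@@]12[C@H](OC(C)=O)C(OC)=C[C@@H](OC(=O)CCC(C)=O)[C@@H]1[C@@H]1C=C[C@H]2C1)OC(C)=O
A1 | alternative 1 | open-chain methyl ester with (Z)-C1=C2, 3-O-TBS, 6-O-TES, 2'-O-TES and a vinyl group on C3 | CCCCCCCCCCC[C@H](C/C(=C/[C@H](O[Si](C)(C)C(C)(C)C)C=C)[C@H](O[Si](CC)(CC)CC)C(=O)OC)O[Si](CC)(CC)CC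
A2 | alternative 1 | tris-silyl ether of the ring diene | CCCCCCCCCCC[C@H](CC1=C[C@H](O[Si](C)(C)C(C)(C)C)C=C(OC)[C@H]1O[Si](CC)(CC)CC)O[Si](CC)(CC)CC
A3 | alternative 2 | open-chain (Z)-alkenyl iodide with 3-O-TBS, (E)-methoxy enal terminus at C6 and chain acetate | CCCCCCCCCCC[C@H](C/C(I)=C/[C@H](O[Si](C)(C)C(C)(C)C)/C=C(OC)\C=O)OC(C)=O
A4 | alternative 2 | 6-hydroxy ring diene, O3 silylated | CCCCCCCCCCC[C@H](CC1=C[C@H](O[Si](C)(C)C(C)(C)C)C=C(OC)[C@H]1O)OC(C)=O
A5 | alternative 3 | acyclic triene with 1,1-disubstituted alkene at C1, 6-OAc, (E)-C4=C5 enol ether, 3-O-TES and vinyl on C3 | CCCCCCCCCCC[C@H](CC(=C)[C@H](OC(C)=O)/C(OC)=C\[C@@H](O[Si](CC)(CC)CC)C=C)OC(C)=O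
A6 | alternative 3 | 3-O-triethylsilyl ether of the target | CCCCCCCCCCC[C@H](CC1=C[C@H](O[Si](CC)(CC)CC)C=C(OC)[C@H]1OC(C)=O)OC(C)=O
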